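## Retrosynthetic overview

1. Target 18 ⇒ hexabenzyl ether 17 (hydrogenolysis last) ⇒ C4–C8 interflavan bond between the C4-activated 7,4'-di-O-benzyl-epiguibourtinidol 13 and tetra-O-benzyl-(−)-epicatechin 15; the lower chroman is bought as chiral pool.
2. 13 ⇒ cis-(2R,3R)-flavan-3-ol 11 (C4–H oxidation) ⇒ racemic flavan-3-one 10, where one dynamic-kinetic-resolution hydrogenation sets C2 and C3 together.
3. 10 ⇒ 3-nitro-2H-chromene 8; the nitro group is the masked C3 carbonyl.
4. Key disconnection: C3–C4 of the upper pyran ring, made by a nitronate (acyl-anion equivalent for C3) attacking the salicylaldehyde carbon C4, in tandem with O1–C2 closure by oxa-Michael addition (nitrostyrene 4 + salicylaldehyde 5).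
5. Ring order: upper pyran ring (step 2), upper C2/C3 stereocentres (step 4), then the interflavan bond with the C4 stereocentre (step 7); the lower unit's rings come preformed.

Assumption: the sense of induction in step 4 is taken from the 2-arylcyclohexanone precedent as I recall it; if the first run gives the (2S,3S) alcohol, the mirror-image catalyst is used with nothing else changed.

## Route

Step 1
Reactants: 1 4-(benzyloxy)benzaldehyde; 2 nitromethane
Product: 4 (E)-1-(benzyloxy)-4-(2-nitrovinyl)benzene, via nitroaldol 3 (not isolated)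
Conditions: NH4OAc (0.5 equiv), MeNO2 (solvent), 100 °C
Reagents that add atoms: none
Why: Henry (nitro-aldol) condensation, in which addition of the nitromethane anion to the aldehyde is followed by E1cB loss of water to give the conjugated (E)-nitroalkene.

Step 2
Reactants: 4 (E)-1-(benzyloxy)-4-(2-nitrovinyl)benzene; 5 4-(benzyloxy)-2-hydroxybenzaldehyde
Product: 8 7-(benzyloxy)-2-[4-(benzyloxy)phenyl]-3-nitro-2H-chromene (racemic), via oxa-Michael adduct 6 (not isolated), via 3-nitrochroman-4-ol 7 (not isolated)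
Conditions: DABCO (0.5 equiv), MeCN, 60 °C
Reagents that add atoms: none
Why: Tandem oxa-Michael/intramolecular Henry (nitro-aldol) condensation: the phenoxide of 5 adds to the β-carbon of 4 to make O1–C2, and the nitronate so formed, a masked acyl anion (d1) for the future C3 carbonyl, attacks the aldehyde carbon C4, so two carbons that are both electrophilic carbonyl carbons in their natural polarity are joined, while E1cB loss of water pulls the reversible cascade to the conjugated nitroalkene; C2 is left racemic on purpose because step 4 corrects it.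

Step 3
Reactants: 8 7-(benzyloxy)-2-[4-(benzyloxy)phenyl]-3-nitro-2H-chromene
Product: 10 7-(benzyloxy)-2-[4-(benzyloxy)phenyl]chroman-3-one (racemic), via ketimine 9 (not isolated)
Conditions: Fe powder (6 equiv), AcOH/H2O 9:1, 80 °C, N2
Reagents that add atoms: water (O)
Why: Reductive Nef-type unmasking (Fe/AcOH reduction of a conjugated nitroalkene): six-electron reduction gives the enamine/ketimine 9, whose hydrolysis reveals the C3 carbonyl, and the benzyl ethers and the C2–O1 bond are inert to Fe/AcOH.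

Step 4
Reactants: 10 7-(benzyloxy)-2-[4-(benzyloxy)phenyl]chroman-3-one (racemic)
Product: 11 (2R,3R)-7-(benzyloxy)-2-[4-(benzyloxy)phenyl]chroman-3-ol
Conditions: H2 (50 atm), RuCl2[(R)-Xyl-SDP][(S,S)-DPEN] (0.5 mol%), KOtBu (10 mol%), iPrOH/toluene 4:1, 25 °C
Reagents that add atoms: none
Why: Proposed new method: Noyori-type asymmetric hydrogenation with dynamic kinetic resolution, closest known reaction type the Ru–diphosphine/diamine hydrogenation of racemic 2-arylcyclohexanones to cis-2-arylcyclohexanols; the C2–H (α-keto, benzylic, α-aryloxy) is racemised by tert-butoxide faster than H2 is transferred, the chiral Ru–H/N–H pocket reduces only the (2R)-ketone and delivers hydride anti to the 2-aryl group, which sets C2 (R) and C3 (R, 2,3-cis) in one operation.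

Step 5
Reactants: 11 (2R,3R)-7-(benzyloxy)-2-[4-(benzyloxy)phenyl]chroman-3-ol
Product: 13 (2R,3R,4S)-7-(benzyloxy)-2-[4-(benzyloxy)phenyl]-4-(2-ethoxyethoxy)chroman-3-ol, via C4 cation DDQH-phenolate ion pair 12 (not isolated)
Conditions: DDQ (1.5 equiv), 2-ethoxyethanol (5 equiv), CH2Cl2, 0 °C → rt
Reagents that add atoms: 2-ethoxyethanol (CCOCCO)
Why: DDQ benzylic oxidation: hydride abstraction from C4, activated by the para 7-benzyloxy group and the ortho ring oxygen, gives the flavan-4-ylium/DDQH-phenolate contact ion pair 12, whose cation is trapped by the alcohol anti to the 3-OH while the phenolate takes up the proton; C2 and C3 are untouched and the C4 configuration does not matter because C4 is ionised again in step 7.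

Step 6
Reactants: 14 (−)-epicatechin
Product: 15 5,7,3',4'-tetra-O-benzyl-(−)-epicatechin
Conditions: BnBr (4.4 equiv), K2CO3 (5 equiv), DMF, 0 °C → rt
Reagents that add atoms: benzyl bromide (BrCc1ccccc1)
Why: Williamson ether synthesis in which carbonate deprotonates only the four phenols (pKa about 9–10), so the secondary 3-OH stays free and no stereocentre is touched.

Step 7
Reactants: 13 (2R,3R,4S)-7-(benzyloxy)-2-[4-(benzyloxy)phenyl]-4-(2-ethoxyethoxy)chroman-3-ol; 15 5,7,3',4'-tetra-O-benzyl-(−)-epicatechin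
Product: 17 (2R,3R)-5,7-bis(benzyloxy)-8-{(2R,3R,4R)-7-(benzyloxy)-2-[4-(benzyloxy)phenyl]-3-hydroxychroman-4-yl}-2-[3,4-bis(benzyloxy)phenyl]chroman-3-ol, via C4 cation triflate ion pair 16 (not isolated)
Conditions: 15 (3 equiv), TMSOTf (0.2 equiv), CH2Cl2, −40 → 0 °C
Reagents that add atoms: none
Why: Lewis acid-promoted SN1 Friedel–Crafts alkylation (interflavan coupling): TMSOTf activates the chelating 2-ethoxyethoxy group and ionises C4 to the flavan-4-ylium triflate ion pair 16, whose cation is attacked by C8 of 15 (the less hindered nucleophilic position of the di-O-benzylphloroglucinol ring, with excess 15 suppressing oligomers) from the β-face, anti to both the axial 3-OH and the 2-aryl group, giving the 3,4-trans (4R) bond as is the rule for 2,3-cis flavan-3-ol electrophiles.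

Step 8
Reactants: 17 (2R,3R)-5,7-bis(benzyloxy)-8-{(2R,3R,4R)-7-(benzyloxy)-2-[4-(benzyloxy)phenyl]-3-hydroxychroman-4-yl}-2-[3,4-bis(benzyloxy)phenyl]chroman-3-ol
Product: 18 (2R,3R)-2-(3,4-dihydroxyphenyl)-8-[(2R,3R,4R)-3,7-dihydroxy-2-(4-hydroxyphenyl)chroman-4-yl]chromane-3,5,7-triol (target)
Conditions: H2 (1 atm), 20% Pd(OH)2/C, THF/MeOH/H2O 20:20:1, rt; Sephadex LH-20
Reagents that add atoms: none
Why: Catalytic hydrogenolysis of the six benzyl ethers over Pearlman's catalyst at 1 atm, conditions under which the doubly benzylic C4–C8 bond, the C2–O1 ethers and all five stereocentres are preserved.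

## Compound list

1 | 4-(benzyloxy)benzaldehyde | O=Cc1ccc(OCc2ccccc2)cc1 | starting material
2 | nitromethane | C[N+](=O)[O-] | starting material
3 | 1-[4-(benzyloxy)phenyl]-2-nitroethanol (racemic, not isolated) | OC(C[N+](=O)[O-])c1ccc(OCc2ccccc2)cc1 | intermediate
4 | (E)-1-(benzyloxy)-4-(2-nitrovinyl)benzene | [O-][N+](=O)/C=C/c1ccc(OCc2ccccc2)cc1 | intermediate
5 | 4-(benzyloxy)-2-hydroxybenzaldehyde | O=Cc1ccc(OCc2ccccc2)cc1O | starting material
6 | 4-(benzyloxy)-2-{1-[4-(benzyloxy)phenyl]-2-nitroethoxy}benzaldehyde (racemic, not isolated) | O=Cc1ccc(OCc2ccccc2)cc1OC(C[N+](=O)[O-])c1ccc(OCc2ccccc2)cc1 | intermediate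
7 | 7-(benzyloxy)-2-[4-(benzyloxy)phenyl]-3-nitrochroman-4-ol (racemic diastereomer mixture, not isolated) | OC1c2ccc(OCc3ccccc3)cc2OC(c2ccc(OCc3ccccc3)cc2)C1[N+](=O)[O-] | intermediate
8 | 7-(benzyloxy)-2-[4-(benzyloxy)phenyl]-3-nitro-2H-chromene (racemic) | [O-][N+](=O)C1=Cc2ccc(OCc3ccccc3)cc2OC1c1ccc(OCc2ccccc2)cc1 | intermediate
9 | 7-(benzyloxy)-2-[4-(benzyloxy)phenyl]chroman-3-imine (racemic, not isolated) | N=C1Cc2ccc(OCc3ccccc3)cc2OC1c1ccc(OCc2ccccc2)cc1 | intermediate
10 | 7-(benzyloxy)-2-[4-(benzyloxy)phenyl]chroman-3-one (racemic) | O=C1Cc2ccc(OCc3ccccc3)cc2OC1c1ccc(OCc2ccccc2)cc1 | intermediate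
11 | (2R,3R)-7-(benzyloxy)-2-[4-(benzyloxy)phenyl]chroman-3-ol | c1ccc(COc2ccc([C@H]3Oc4cc(OCc5ccccc5)ccc4C[C@H]3O)cc2)cc1 | intermediate
12 | (2R,3R)-7-(benzyloxy)-2-[4-(benzyloxy)phenyl]-3-hydroxychroman-4-ylium 2,3-dichloro-5,6-dicyano-4-hydroxyphenolate (contact ion pair, not isolated) | c1ccc(COc2ccc([C@H]3Oc4cc(OCc5ccccc5)ccc4[CH+][C@H]3O)cc2)cc1.[O-]c1c(Cl)c(Cl)c(O)c(C#N)c1C#N | intermediate
13 | (2R,3R,4S)-7-(benzyloxy)-2-[4-(benzyloxy)phenyl]-4-(2-ethoxyethoxy)chroman-3-ol | c1ccc(COc2ccc([C@H]3Oc4cc(OCc5ccccc5)ccc4[C@H](OCCOCC)[C@H]3O)cc2)cc1 | intermediate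
14 | (−)-epicatechin, (2R,3R)-2-(3,4-dihydroxyphenyl)chromane-3,5,7-triol | c1c(O)cc(O)c2c1O[C@H](c1ccc(O)c(O)c1)[C@H](O)C2 | starting material
15 | 5,7,3',4'-tetra-O-benzyl-(−)-epicatechin, (2R,3R)-5,7-bis(benzyloxy)-2-[3,4-bis(benzyloxy)phenyl]chroman-3-ol | c1c(OCc3ccccc3)cc(OCc3ccccc3)c2c1O[C@H](c1ccc(OCc3ccccc3)c(OCc3ccccc3)c1)[C@H](O)C2 | intermediate
16 | (2R,3R)-7-(benzyloxy)-2-[4-(benzyloxy)phenyl]-3-hydroxychroman-4-ylium trifluoromethanesulfonate (contact ion pair, not isolated) | c1ccc(COc2ccc([C@H]3Oc4cc(OCc5ccccc5)ccc4[CH+][C@H]3O)cc2)cc1.[O-]S(=O)(=O)C(F)(F)F | intermediate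
17 | (2R,3R)-5,7-bis(benzyloxy)-8-{(2R,3R,4R)-7-(benzyloxy)-2-[4-(benzyloxy)phenyl]-3-hydroxychroman-4-yl}-2-[3,4-bis(benzyloxy)phenyl]chroman-3-ol | c1ccccc1COc1ccc([C@H]2Oc3cc(OCc6ccccc6)ccc3[C@H](c3c(OCc6ccccc6)cc(OCc6ccccc6)c4c3O[C@H](c3ccc(OCc6ccccc6)c(OCc6ccccc6)c3)[C@H](O)C4)[C@H]2O)cc1 | intermediate
18 | (2R,3R)-2-(3,4-dihydroxyphenyl)-8-[(2R,3R,4R)-3,7-dihydroxy-2-(4-hydroxyphenyl)chroman-4-yl]chromane-3,5,7-triol, epiguibourtinidol-(4β→8)-epicatechin | Oc1ccc([C@H]2Oc3cc(O)ccc3[C@H](c3c(O)cc(O)c4c3O[C@H](c3ccc(O)c(O)c3)[C@H](O)C4)[C@H]2O)cc1 | target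

## Count and risks

Total step count: 8. Longest linear sequence: 7 (steps 1, 2, 3, 4, 5, 7, 8; step 6 is the one-step side branch).

Most likely to fail, step 3 (the flavan-3-one 10 is air- and acid-sensitive and the one-pot iron reduction may stall at the oxime or over-reduce to the amine). The fallback sets out from 8 and comes back at 10. Conjugate reduction of the nitroalkene with NaBH4 (silica gel, CHCl3/iPrOH) gives 7-(benzyloxy)-2-[4-(benzyloxy)phenyl]-3-nitrochromane F1. Its nitronate (NaOMe, MeOH) is then unmasked by a McMurry-type Nef reaction with buffered TiCl3 (NH4OAc, pH 5–6) to give 10. Any retro-oxa-Michael opening and reclosure of the nitronate only scrambles C2, which is racemic at this stage anyway.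

Most likely to fail, step 4 (untested substrate class; self-aldol of 10 under base, or wrong or low enantioselectivity). The fallback sets out from 10 and comes back at 17, replacing catalytic enantiocontrol by resolution through the chiral lower unit. L-Selectride (THF, −78 °C) reduces racemic 10 anti to the 2-aryl group to the racemic 2,3-cis alcohol, that is 11 together with its enantiomer (2S,3S)-7-(benzyloxy)-2-[4-(benzyloxy)phenyl]chroman-3-ol F2. The racemate is taken through the DDQ/2-ethoxyethanol oxidation of step 5 to 13 plus its enantiomer (2S,3S,4R)-7-(benzyloxy)-2-[4-(benzyloxy)phenyl]-4-(2-ethoxyethoxy)chroman-3-ol F3. TMSOTf coupling with enantiopure 15 under the step 7 conditions then gives 17 and the diastereomer (2R,3R)-5,7-bis(benzyloxy)-8-{(2S,3S,4S)-7-(benzyloxy)-2-[4-(benzyloxy)phenyl]-3-hydroxychroman-4-yl}-2-[3,4-bis(benzyloxy)phenyl]chroman-3-ol F4, which is removed by chromatography. At most half of the upper unit is used.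

Most likely to fail, step 5 (DDQ may abstract the C2–H, which is p-alkoxybenzylic and α to oxygen, instead of the less activated 5-deoxy C4–H). The fallback sets out from 8 and comes back at 17, putting the C4 oxygen in before the ketone exists. Nucleophilic epoxidation of 8 (tBuOOH, DBU, THF, 0 °C) gives 7-(benzyloxy)-2-[4-(benzyloxy)phenyl]-3,4-epoxy-3-nitrochromane F5. Warming F5 with 2-ethoxyethanol and NaHCO3 opens the epoxide at the benzylic C4 with loss of nitrite to give 7-(benzyloxy)-2-[4-(benzyloxy)phenyl]-4-(2-ethoxyethoxy)chroman-3-one F6. Hydrogenation of F6 under the step 4 conditions (C2 and C4 both epimerise; hydride enters anti to both substituents) gives the all-cis (2R,3R,4R)-7-(benzyloxy)-2-[4-(benzyloxy)phenyl]-4-(2-ethoxyethoxy)chroman-3-ol F7, the C4 epimer of 13. Under the step 7 conditions F7 ionises to the same triflate ion pair 16 and is coupled with 15 to give 17.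

Further compounds
F1 | step 3 | 7-(benzyloxy)-2-[4-(benzyloxy)phenyl]-3-nitrochromane (racemic) | [O-][N+](=O)C1Cc2ccc(OCc3ccccc3)cc2OC1c1ccc(OCc3ccccc3)cc1
F2 | step 4 | (2S,3S)-7-(benzyloxy)-2-[4-(benzyloxy)phenyl]chroman-3-ol | c1ccc(COc2ccc([C@@H]3Oc4cc(OCc5ccccc5)ccc4C[C@@H]3O)cc2)cc1
F3 | step 4 | (2S,3S,4R)-7-(benzyloxy)-2-[4-(benzyloxy)phenyl]-4-(2-ethoxyethoxy)chroman-3-ol | c1ccc(COc2ccc([C@@H]3Oc4cc(OCc5ccccc5)ccc4[C@@H](OCCOCC)[C@@H]3O)cc2)cc1
F4 | step 4 | (2R,3R)-5,7-bis(benzyloxy)-8-{(2S,3S,4S)-7-(benzyloxy)-2-[4-(benzyloxy)phenyl]-3-hydroxychroman-4-yl}-2-[3,4-bis(benzyloxy)phenyl]chroman-3-ol | c1ccccc1COc1ccc([C@@H]2Oc3cc(OCc6ccccc6)ccc3[C@@H](c3c(OCc6ccccc6)cc(OCc6ccccc6)c4c3O[C@H](c3ccc(OCc6ccccc6)c(OCc6ccccc6)c3)[C@H](O)C4)[C@@H]2O)cc1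
F5 | step 5 | 7-(benzyloxy)-2-[4-(benzyloxy)phenyl]-3,4-epoxy-3-nitrochromane (racemic) | [O-][N+](=O)C12OC1c1ccc(OCc3ccccc3)cc1OC2c1ccc(OCc3ccccc3)cc1
F6 | step 5 | 7-(benzyloxy)-2-[4-(benzyloxy)phenyl]-4-(2-ethoxyethoxy)chroman-3-one (racemic) | O=C1C(OCCOCC)c2ccc(OCc3ccccc3)cc2OC1c1ccc(OCc3ccccc3)cc1
F7 | step 5 | (2R,3R,4R)-7-(benzyloxy)-2-[4-(benzyloxy)phenyl]-4-(2-ethoxyethoxy)chroman-3-ol | c1ccc(COc2ccc([C@H]3Oc4cc(OCc5ccccc5)ccc4[C@@H](OCCOCC)[C@H]3O)cc2)cc1
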